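The 27-membered ring of 26-hexacosanolide consists of one ester (ring O, carbonyl C1) and an unbranched run of 25 methylenes, C2 to C26. Because no substituent marks any position, the ring is cut at C3–C4: a primary radical at C4, freed from a redox-active ester by loss of CO2, adds to the terminal carbon C3 of an acrylate held on the C26 oxygen. This single operation closes the macrocycle with the lactone ester already in place and the chain saturated. The precursor is the N-hydroxyphthalimide ester of 24-(acryloyloxy)tetracosanoic acid, whose C24 chain is assembled by anodic Kolbe cross-coupling of a C16 with a C10 acid.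

Key step: step 6

Remark: positions C1 to C26 are numbered as in the lactone (C1 carbonyl, C26 on the ring oxygen); the acid end is carried as a tert-butyl ester, taken from purchasable 10-tert-butoxy-10-oxodecanoic acid, so that it can later be freed by acid without touching the acrylate.

Step 1
Reactants: 1 16-hydroxyhexadecanoic acid
Product: 2 16-acetoxyhexadecanoic acid
Conditions: AcCl (5 equiv), CH2Cl2, 0 °C to reflux; then H2O/THF, rt
Reagents that add atoms: acetyl chloride, CC(=O)Cl
Why: O-acylation of the primary alcohol by an acid chloride without base, under which the carboxyl group stays protonated and unesterified, gives the acetate that shields the hydroxyl from anodic oxidation and self-esterification in the electrolysis.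

Step 2
Reactants: 2 16-acetoxyhexadecanoic acid; 3 10-tert-butoxy-10-oxodecanoic acid (mono-tert-butyl sebacate, 4 equiv)
Product: 5 tert-butyl 24-hydroxytetracosanoate, via tert-butyl 24-acetoxytetracosanoate 4 (not isolated)
Conditions: Pt foil anode and cathode, undivided cell, NaOMe (5 mol% of total acid), MeOH, 0.25 A cm-2, 45 °C, until faintly basic; then K2CO3 (0.3 equiv), MeOH/THF, rt
Reagents that add atoms: none
Why: Mixed Kolbe electrolysis, in which each carboxylate is oxidised at the platinum anode, loses CO2 and leaves a primary radical, joins AcO(CH2)15• with •(CH2)8CO2tBu at the future C11–C12 bond, the excess of the cheap half-ester 3 steering 2 into the cross product; carbonate-catalysed methanolysis (Zemplén-type transesterification) in the same pot then removes the acetate but not the hindered tert-butyl ester, so that 5 separates easily on silica from the hydroxyl-free C18 diester and the far more polar C30 diol of symmetrical coupling.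

Step 3
Reactants: 5 tert-butyl 24-hydroxytetracosanoate; 6 acryloyl chloride
Product: 7 tert-butyl 24-(acryloyloxy)tetracosanoate
Conditions: Et3N, BHT (cat.), CH2Cl2, 0 °C to rt
Reagents that add atoms: none
Why: Acylation of the primary alcohol by the acid chloride with Et3N as HCl acceptor (nucleophilic acyl substitution) is clean because the carboxyl end is locked as its tert-butyl ester, so no mixed anhydride or oligoester can arise, and BHT at low temperature holds back polymerisation of the acrylate.

Step 4
Reactants: 7 tert-butyl 24-(acryloyloxy)tetracosanoate
Product: 8 24-(acryloyloxy)tetracosanoic acid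
Conditions: TFA/CH2Cl2 (1:4), BHT (cat.), 0 °C to rt
Reagents that add atoms: none
Why: Acidolysis of the tert-butyl ester (alkyl–oxygen cleavage through the tert-butyl cation, lost as 2-methylpropene) frees the carboxylic acid, whereas the acrylate ester of a primary alcohol cannot ionise in this way and survives.

Step 5
Reactants: 8 24-(acryloyloxy)tetracosanoic acid
Product: 9 1,3-dioxoisoindolin-2-yl 24-(acryloyloxy)tetracosanoate
Conditions: N-hydroxyphthalimide (1.05 equiv), DIC, DMAP (5 mol%), CH2Cl2, 0 °C to rt, dark
Reagents that add atoms: N-hydroxyphthalimide, O=C1c2ccccc2C(=O)N1O
Why: Steglich-type carbodiimide esterification, in which DIC converts the acid into an O-acylisourea that the acidic N-hydroxyphthalimide intercepts, runs under cold, near-neutral conditions that leave the acrylate untouched.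

Step 6
Reactants: 9 1,3-dioxoisoindolin-2-yl 24-(acryloyloxy)tetracosanoate
Product: 10 26-hexacosanolide
Conditions: Ru(bpy)3(PF6)2 (5 mol%), Hantzsch ester (diethyl 2,6-dimethyl-1,4-dihydropyridine-3,5-dicarboxylate, 1.5 equiv), iPr2NEt (2 equiv), degassed CH2Cl2, blue LEDs, rt; 9 added by syringe pump over 12 h, final 1 mM
Reagents that add atoms: none
Why: Under blue light the excited Ru(bpy)3(PF6)2 is quenched reductively by the Hantzsch ester, and the reduced ruthenium complex passes one electron to the phthalimide unit of 9, whose N–O bond breaks with loss of CO2 and phthalimide anion to leave a primary radical at C4. This nucleophilic radical adds to the electron-poor terminal carbon C3 of the acrylate, which forms the C3–C4 bond and closes the only ring in a 27-endo-trig mode; the ester-stabilised radical at C2 then takes a hydrogen atom from the Hantzsch ester, so the saturated lactone 10 results directly. Precedent of the same type exists in three forms: tin-hydride chain reactions that cyclise iodoalkyl acrylates through the alkene terminus to large lactones, light-driven decarboxylative conjugate additions that close peptide macrocycles onto acrylamides, and bimolecular conjugate additions of radicals from N-(acyloxy)phthalimides under the same kind of reductive photocatalysis. No stereocentre and no double bond is created, so no stereocontrol is required. The step needs ring closure to outrun hydrogen transfer to the C4 radical and addition to the acrylate of a second molecule; this is secured by the polarity match, the strain-free 23-carbon polymethylene tether, the preference for attack at the unsubstituted alkene terminus (26-exo attack at C2 would give an unstabilised primary radical) and millimolar concentrations of both 9 and the hydrogen donor.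

Compound list
1 | 16-hydroxyhexadecanoic acid | OCCCCCCCCCCCCCCCC(=O)O | starting material
2 | 16-acetoxyhexadecanoic acid | CC(=O)OCCCCCCCCCCCCCCCC(=O)O | intermediate
3 | 10-tert-butoxy-10-oxodecanoic acid (mono-tert-butyl sebacate) | CC(C)(C)OC(=O)CCCCCCCCC(=O)O | starting material
4 | tert-butyl 24-acetoxytetracosanoate (formed in the flask, not isolated) | CC(=O)OCCCCCCCCCCCCCCCCCCCCCCCC(=O)OC(C)(C)C | intermediate
5 | tert-butyl 24-hydroxytetracosanoate | OCCCCCCCCCCCCCCCCCCCCCCCC(=O)OC(C)(C)C | intermediate
6 | acryloyl chloride | C=CC(=O)Cl | starting material
7 | tert-butyl 24-(acryloyloxy)tetracosanoate | C=CC(=O)OCCCCCCCCCCCCCCCCCCCCCCCC(=O)OC(C)(C)C | intermediate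
8 | 24-(acryloyloxy)tetracosanoic acid | C=CC(=O)OCCCCCCCCCCCCCCCCCCCCCCCC(=O)O | intermediate
9 | 1,3-dioxoisoindolin-2-yl 24-(acryloyloxy)tetracosanoate | C=CC(=O)OCCCCCCCCCCCCCCCCCCCCCCCC(=O)ON1C(=O)c2ccccc2C1=O | intermediate
10 | 26-hexacosanolide (oxacycloheptacosan-2-one) | O=C1CCCCCCCCCCCCCCCCCCCCCCCCCO1 | target

Total steps: 6. Longest linear sequence: 6 steps (1 to 10 through 2, 5, 7, 8 and 9); 3 and 6 enter as purchased inputs.

Steps most likely to fail

1. Step 6. The C4 radical may be quenched by hydrogen transfer before it reaches the acrylate, or it may add to the acrylate of a second molecule so that oligomerisation outpaces ring closure. The fallback closes the ring at the ester C–O bond instead. Setting out from 2, a second mixed Kolbe electrolysis with purchasable 12-methoxy-12-oxododecanoic acid (Pt electrodes, NaOMe, MeOH, 45 °C) would give methyl 26-acetoxyhexacosanoate F1. Saponification of both esters (KOH, EtOH/H2O, reflux; then HCl) would give 26-hydroxyhexacosanoic acid F2. Activation with 2,4,6-trichlorobenzoyl chloride and Et3N in THF would give 26-hydroxyhexacosanoic 2,4,6-trichlorobenzoic anhydride F3. Slow addition of F3 to DMAP in refluxing toluene at high dilution (Yamaguchi macrolactonisation) returns to the route at 10.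

2. Step 2. Symmetrical coupling of each acid may dominate over cross-coupling, waxy products may coat the anode and stop the current, and over-oxidation of the radicals to cations may divert material. The fallback joins the chain by olefination instead of radical coupling. Setting out from 1, tert-butyl 2,2,2-trichloroacetimidate in CH2Cl2/cyclohexane without Lewis acid would esterify only the carboxyl group to give tert-butyl 16-hydroxyhexadecanoate F4. Dess–Martin periodinane (NaHCO3, CH2Cl2) would give tert-butyl 16-oxohexadecanoate F5. 8-Bromooctan-1-ol and PPh3 (MeCN, reflux) would give (8-hydroxyoctyl)triphenylphosphonium bromide F6. Its ylide (2 equiv NaN(SiMe3)2, THF, −78 °C to rt) would undergo Wittig olefination with F5 to give tert-butyl (16Z)-24-hydroxytetracos-16-enoate F7. Hydrogenation (H2, Pd/C, EtOAc) returns to the route at 5.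

3. Step 5. N-Hydroxyphthalimide may add in conjugate fashion to the acrylate under the basic catalyst, the O-acylisourea may rearrange to an N-acylurea, and the active ester may hydrolyse or the acrylate polymerise during purification. The fallback uses a halide in place of the active ester as radical precursor. Setting out from 8, Hunsdiecker-type decarboxylative iodination (PhI(OAc)2, I2, cyclohexane, visible light, reflux) would give 23-iodotricosyl acrylate F8. Slow addition of Bu3SnH and AIBN to a dilute solution of F8 in refluxing benzene (tin-hydride radical macrocyclisation through the acrylate terminus) returns to the route at 10.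

Further compounds
F1 | step 6 | methyl 26-acetoxyhexacosanoate | CC(=O)OCCCCCCCCCCCCCCCCCCCCCCCCCC(=O)OC
F2 | step 6 | 26-hydroxyhexacosanoic acid | OCCCCCCCCCCCCCCCCCCCCCCCCCC(=O)O
F3 | step 6 | 26-hydroxyhexacosanoic 2,4,6-trichlorobenzoic anhydride | OCCCCCCCCCCCCCCCCCCCCCCCCCC(=O)OC(=O)c1c(Cl)cc(Cl)cc1Cl
F4 | step 2 | tert-butyl 16-hydroxyhexadecanoate | OCCCCCCCCCCCCCCCC(=O)OC(C)(C)C
F5 | step 2 | tert-butyl 16-oxohexadecanoate | O=CCCCCCCCCCCCCCCC(=O)OC(C)(C)C
F6 | step 2 | (8-hydroxyoctyl)triphenylphosphonium bromide | OCCCCCCCC[P+](c1ccccc1)(c1ccccc1)c1ccccc1.[Br-]
F7 | step 2 | tert-butyl (16Z)-24-hydroxytetracos-16-enoate | OCCCCCCC/C=C\CCCCCCCCCCCCCCC(=O)OC(C)(C)C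
F8 | step 5 | 23-iodotricosyl acrylate | C=CC(=O)OCCCCCCCCCCCCCCCCCCCCCCCI
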